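**Take the zero.** Start from the racemate, whose excess is zero by symmetry: charged equally, the two substrates can differ afterwards by what reaction took from them. I called the product lead L the excess of left-handed over right-handed among the substrate that has reacted. If substrate goes to product and nowhere else, as I assumed, the excess of right-handed substrate among what is left equals L times the reacted share divided by the unreacted share.

common to all: left-handed substrate 0.050 M; right-handed substrate 0.050 M; catalyst 0.55 mM
- cedar: partner 0.072 M; run made earlier
- elm: partner 0.14 M; run made earlier
- summer: partner 0.0550 M; time 25 h
- spring: partner 0.120 M; time 25 h

- cedar (time / h: right-handed substrate / %, left-handed substrate / %): 1.33: 45, 47; 3.00: 45, 41; 6.00: 42, 38; 10.0: 39, 34; 12.0: 40, 35; 20.0: 42, 33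
- elm (time / h: right-handed substrate / %, left-handed substrate / %): 1.33: 45, 39; 2.50: 43, 34; 4.00: 36, 31; 6.00: 34, 28; 10.0: 33, 25; 20.0: 35, 19

(scatter of a reading: 2 percentage points)

- catalyst is single-handed; left-handed substrate and right-handed substrate are mirror images of each other, charged as a racemate, each of them at the stated concentration
- an excess is the difference of the two amounts in percent of their sum
- an excess is below zero if the other one leads

1. the flask that ends with the higher excess of right-handed substrate over left-handed substrate among what is left of the two, or "neither" when 2 percentage points or less lies between them (summer / spring / neither)
2. excess of right-handed substrate over left-handed substrate among what is left of the two at the end, summer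
3. excess of right-handed substrate over left-handed substrate among what is left of the two at the end, spring

**First estimate.** Elm's last reading gave L = 34.8%. But that is one reading, and scatter moves it by about 6.15%.

**Better estimate.** In elm the two substrates together went from 58.0% to 54.0% over the last two readings, and cedar's sum barely moved, so I averaged those pairs. Cedar had lost 25.0% with a lead of 7.00%, and elm 44.0% with 12.0%. So L read 28.0% and 27.3%, and pooled 27.5%.

**The reacted share.** I still needed that share. Substrate lost per partner charged read 34.7% in cedar and 31.4% in elm. These differ, so I used the nearer run for each flask. That gave 19.1% reacted in summer and 37.7% in spring, hence excesses of 6.50% and 16.7%.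

**The result.** The forecast also chose spring, with 9% for summer and 30% for spring, higher than my spring, on the ground that “Elm's excess is still climbing”. The flasks gave 8.61% in summer and 19.1% in spring. In spring, partner, the first to run out although its charge exceeded that of the two substrates together, stood at 0.65% of its charge after 25.0 h, less than the 47% of left-handed substrate remaining. Spring's reacted share was 42.0%, above my 37.7%, and with it L gives 19.9%.

    partner + catalyst + left-handed substrate → catalyst + left-handed product (k = 43.0 L² mol⁻² min⁻¹)
    partner + catalyst + right-handed substrate → catalyst + right-handed product (k = 21.0 L² mol⁻² min⁻¹)
    partner → decomposed reagent (k = 0.00220 min⁻¹)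
    2 partner → homo dimer (k = 0.00190 L mol⁻¹ min⁻¹)

**Second flask.** A neighbour of spring with 1.4 × 10⁻⁴ M of catalyst, a quarter of spring's, ended with 38.9% left-handed and 44.2% right-handed substrate, so 16.9% had reacted and L gives 5.59%. The computed excess is 6.41%.

All runs were computed for an exercise; the scatter is artificial.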